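**Remark on the chemistry (assumption):** the (R,R) antipode of the chiral diene ligand is assumed to deliver the aryl group to the face of C2 that gives 2S; if the sense is the opposite, the (S,S) ligand is to be used. TIPS = triisopropylsilyl.

## Retrosynthetic overview

1. End game: both phenols are freed last; the (Z)-enal comes from a (Z)-allylic alcohol, made by Lindlar reduction of an arylpropargyl alcohol installed at C5–Br by Sonogashira coupling; the 4-hydroxybenzoate is put on the C3 CH2OH, which comes from a C3 ester.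
2. Key disconnection: the bond between the guaiacyl ring carbon and C2 of the dihydrofuran ring, made by enantioselective Rh/chiral-diene conjugate arylation of a flat, achiral benzofuran-3-carboxylate with an arylboronic acid; the same flask sets C2 (catalyst) and C3 (equilibration to trans).
3. Enabling feature: with the C3 side-chain carbon at the ester level and the five-membered ring at the benzofuran level, O1–C2=C3–C(=O)OEt is a β-aryloxy acrylate. C2 is its electrophilic β-carbon, and C3 becomes an epimerizable α-aryl ester carbon next to C2.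
4. Ring order: the benzene rings are bought; the furan ring is built first as an aromatic benzofuran (step 1) and is dearomatized in the key step; no other ring is formed.

Key step: step 4

## Route

Step 1
Reactants: 1 5-bromo-2-hydroxy-3-methoxybenzaldehyde; 2 ethyl diazoacetate
Product: 4 ethyl 5-bromo-7-methoxy-1-benzofuran-3-carboxylate, via hemiacetal 3 (not isolated)
Conditions: HBF4·OEt2 (10 mol %), CH2Cl2, rt; then conc. H2SO4, rt
Reagents that add atoms: none
Why: Acid-catalysed addition of the diazoacetate to the salicylaldehyde with 1,2-aryl shift (Roskamp-type homologation) should give the 2-aryl-3-hydroxyacrylate, which closes to the cyclic hemiacetal and is dehydrated by H2SO4 to the aromatic benzofuran-3-carboxylate; no stereocenter is formed.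

Step 2
Reactants: 5 4-bromo-2-methoxyphenol
Product: 6 (4-bromo-2-methoxyphenoxy)triisopropylsilane
Conditions: TIPSCl, imidazole, DMF, rt
Reagents that add atoms: triisopropylsilyl chloride, CC(C)[Si](Cl)(C(C)C)C(C)C
Why: Standard silylation of a phenol; the TIPS ether is chosen because it should survive mild aqueous base, hydride and amine bases and still leave with fluoride at the end.

Step 3
Reactants: 6 (4-bromo-2-methoxyphenoxy)triisopropylsilane
Product: 9 [3-methoxy-4-(triisopropylsilyloxy)phenyl]boronic acid, via aryllithium 7 (not isolated), via lithium aryltriisopropoxyborate 8 (not isolated)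
Conditions: n-BuLi, THF, −78 °C; B(OiPr)3, −78 °C → rt; 1 M HCl, 0 °C
Reagents that add atoms: triisopropyl borate, CC(C)OB(OC(C)C)OC(C)C; water, O
Why: Bromine–lithium exchange followed by borate trapping and hydrolysis is a standard arylboronic acid synthesis; lithium sits para to the silyloxy group, so no silyl migration is expected.

Step 4
Reactants: 4 ethyl 5-bromo-7-methoxy-1-benzofuran-3-carboxylate; 9 [3-methoxy-4-(triisopropylsilyloxy)phenyl]boronic acid
Product: 11 ethyl (2S,3S)-5-bromo-7-methoxy-2-[3-methoxy-4-(triisopropylsilyloxy)phenyl]-2,3-dihydro-1-benzofuran-3-carboxylate (trans), via cis ester 10 (not isolated)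
Conditions: [RhCl(C2H4)2]2 (2.5 mol %), (R,R)-Ph-bod* (5.5 mol %), 9 (2.5 equiv), KOH (0.2 equiv), 1,4-dioxane/H2O (10:1), 60 °C; then DBU (1.0 equiv), 60 °C
Reagents that add atoms: none
Why: Proposed new method: an aryl–Rh(I) species, formed by transmetalation of 9 to the chiral-diene Rh–OH complex, should insert the C2=C3 bond of 4 with aryl at C2 (the β-carbon of the β-aryloxy acrylate O1–C2=C3–CO2Et) and Rh at C3 as an oxa-π-allyl enolate, which water protonates to release the 2,3-dihydrobenzofuran and regenerate Rh–OH. The closest known reaction type is the Rh- or Pd-catalysed asymmetric 1,4-addition of arylboronic acids to chromones, coumarins and other β-oxy enoates (Hayashi–Miyaura reaction), and the acrylate-like character of this C2=C3 bond is supported by the known Mg/MeOH conjugate reduction and Heck-type C2 arylation of benzofuran-3-carboxylates. No ring is closed; the furan ring is dearomatized, which should cost little because its resonance energy is small and is outweighed by the new C–C bond. C2 is set by the chiral diene, which selects the enantioface of the flat heteroarene during insertion; C3 is set under thermodynamic control, because the α-aryl ester proton is acidic and the base funnels the kinetic cis ester 10 into the trans ester with the C2 aryl and C3 ester on opposite faces. The step needs regioselectivity (secured by the ester, which makes C2 the electrophilic terminus), chemoselectivity over C5–Br (Rh(I)–diene complexes should not insert into aryl bromides under these conditions), and freedom from rearomatization and ring opening (after syn insertion no syn β-hydrogen is present, and loss of aryloxide from the enolate is the reverse of a 5-endo-trig closure).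

Step 5
Reactants: 11 ethyl (2S,3S)-5-bromo-7-methoxy-2-[3-methoxy-4-(triisopropylsilyloxy)phenyl]-2,3-dihydro-1-benzofuran-3-carboxylate
Product: 12 [(2S,3R)-5-bromo-7-methoxy-2-[3-methoxy-4-(triisopropylsilyloxy)phenyl]-2,3-dihydro-1-benzofuran-3-yl]methanol
Conditions: DIBAL-H (3 equiv), CH2Cl2, −78 → 0 °C; Rochelle salt work-up
Reagents that add atoms: none
Why: Ester-to-alcohol reduction with DIBAL-H under non-basic, cold conditions should leave the aryl bromide, the silyl ether and both stereocenters untouched; C3 is no longer epimerizable after this step (the descriptor changes from S to R only through CIP priorities).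

Step 6
Reactants: 13 4-hydroxybenzoic acid
Product: 15 4-(triisopropylsilyloxy)benzoic acid, via bis-silyl compound 14 (not isolated)
Conditions: TIPSCl (2.2 equiv), imidazole, DMF, rt; then K2CO3 (1.2 equiv), THF/H2O, rt; 1 M HCl to pH 4
Reagents that add atoms: triisopropylsilyl chloride, CC(C)[Si](Cl)(C(C)C)C(C)C
Why: Exhaustive silylation followed by selective hydrolysis of the much more labile silyl ester is a standard way to O-silylated hydroxybenzoic acids.

Step 7
Reactants: 12 [(2S,3R)-5-bromo-7-methoxy-2-[3-methoxy-4-(triisopropylsilyloxy)phenyl]-2,3-dihydro-1-benzofuran-3-yl]methanol; 15 4-(triisopropylsilyloxy)benzoic acid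
Product: 16 [(2S,3R)-5-bromo-7-methoxy-2-[3-methoxy-4-(triisopropylsilyloxy)phenyl]-2,3-dihydro-1-benzofuran-3-yl]methyl 4-(triisopropylsilyloxy)benzoate
Conditions: DCC, DMAP (cat.), CH2Cl2, 0 °C → rt
Reagents that add atoms: none
Why: Steglich esterification of a primary alcohol; the only free hydroxyl in either partner is the one to be acylated.

Step 8
Reactants: 16 the aryl bromide ester from step 7; 17 prop-2-yn-1-ol
Product: 18 [(2S,3R)-5-(3-hydroxyprop-1-yn-1-yl)-7-methoxy-2-[3-methoxy-4-(triisopropylsilyloxy)phenyl]-2,3-dihydro-1-benzofuran-3-yl]methyl 4-(triisopropylsilyloxy)benzoate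
Conditions: PdCl2(PhCN)2 (3 mol %), [(t-Bu)3PH]BF4 (6 mol %), CuI (2 mol %), i-Pr2NH, 1,4-dioxane, rt
Reagents that add atoms: none
Why: Sonogashira coupling; the bulky electron-rich phosphine should allow oxidative addition into the electron-rich aryl bromide at room temperature, and the amine base should spare ester and silyl ethers.

Step 9
Reactants: 18 the arylpropargyl alcohol from step 8
Product: 19 [(2S,3R)-5-[(1Z)-3-hydroxyprop-1-en-1-yl]-7-methoxy-2-[3-methoxy-4-(triisopropylsilyloxy)phenyl]-2,3-dihydro-1-benzofuran-3-yl]methyl 4-(triisopropylsilyloxy)benzoate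
Conditions: H2 (1 atm), Lindlar catalyst, quinoline, EtOAc, rt, monitored for uptake of 1 equiv
Reagents that add atoms: none
Why: Lindlar semi-hydrogenation delivers both hydrogens to one face of the alkyne and should give the (Z)-alkene; the benzylic C2–O bond and the ester are not expected to react on the poisoned catalyst.

Step 10
Reactants: 19 the (Z)-allylic alcohol from step 9
Product: 20 [(2S,3R)-7-methoxy-2-[3-methoxy-4-(triisopropylsilyloxy)phenyl]-5-[(1Z)-3-oxoprop-1-en-1-yl]-2,3-dihydro-1-benzofuran-3-yl]methyl 4-(triisopropylsilyloxy)benzoate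
Conditions: TEMPO (10 mol %), PhI(OAc)2 (1.1 equiv), CH2Cl2, 0 °C → rt, dark
Reagents that add atoms: none
Why: Oxoammonium (TEMPO/PhI(OAc)2) oxidation of a primary allylic alcohol is mild and near-neutral and should preserve the (Z)-geometry; both phenols are masked, so the iodine(III) oxidant has no phenol to attack.

Step 11
Reactants: 20 the bis-silylated (Z)-enal from step 10
Product: 21 [(2S,3R)-2-(4-hydroxy-3-methoxyphenyl)-7-methoxy-5-[(1Z)-3-oxoprop-1-en-1-yl]-2,3-dihydro-1-benzofuran-3-yl]methyl 4-hydroxybenzoate (CNP0400980.1)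
Conditions: TBAF (2.5 equiv), AcOH (2.5 equiv), THF, 0 °C, dark
Reagents that add atoms: none
Why: Fluoride cleavage of aryl silyl ethers, buffered with acetic acid so that free phenoxide, which could cleave the benzoate or isomerize the (Z)-enal, is not built up.

## Compound list

1 | 5-bromo-2-hydroxy-3-methoxybenzaldehyde | COc1cc(Br)cc(C=O)c1O | starting material
2 | ethyl diazoacetate | CCOC(=O)C=[N+]=[N-] | starting material
3 | ethyl 5-bromo-2-hydroxy-7-methoxy-2,3-dihydro-1-benzofuran-3-carboxylate (hemiacetal, mixture of stereoisomers, not isolated) | CCOC(=O)C1C(O)Oc2c(OC)cc(Br)cc12 | intermediate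
4 | ethyl 5-bromo-7-methoxy-1-benzofuran-3-carboxylate | CCOC(=O)c1coc2c(OC)cc(Br)cc12 | intermediate
5 | 4-bromo-2-methoxyphenol | COc1cc(Br)ccc1O | starting material
6 | (4-bromo-2-methoxyphenoxy)triisopropylsilane | COc1cc(Br)ccc1O[Si](C(C)C)(C(C)C)C(C)C | intermediate
7 | [3-methoxy-4-(triisopropylsilyloxy)phenyl]lithium (not isolated) | [Li]c1ccc(O[Si](C(C)C)(C(C)C)C(C)C)c(OC)c1 | intermediate
8 | lithium [3-methoxy-4-(triisopropylsilyloxy)phenyl]triisopropoxyborate (not isolated) | [Li+].CC(C)O[B-](OC(C)C)(OC(C)C)c1ccc(O[Si](C(C)C)(C(C)C)C(C)C)c(OC)c1 | intermediate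
9 | [3-methoxy-4-(triisopropylsilyloxy)phenyl]boronic acid | COc1cc(B(O)O)ccc1O[Si](C(C)C)(C(C)C)C(C)C | intermediate
10 | ethyl (2S,3R)-5-bromo-7-methoxy-2-[3-methoxy-4-(triisopropylsilyloxy)phenyl]-2,3-dihydro-1-benzofuran-3-carboxylate (cis, not isolated) | COc1cc([C@H]2Oc3c(OC)cc(Br)cc3[C@H]2C(=O)OCC)ccc1O[Si](C(C)C)(C(C)C)C(C)C | intermediate
11 | ethyl (2S,3S)-5-bromo-7-methoxy-2-[3-methoxy-4-(triisopropylsilyloxy)phenyl]-2,3-dihydro-1-benzofuran-3-carboxylate (trans) | COc1cc([C@H]2Oc3c(OC)cc(Br)cc3[C@@H]2C(=O)OCC)ccc1O[Si](C(C)C)(C(C)C)C(C)C | intermediate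
12 | [(2S,3R)-5-bromo-7-methoxy-2-[3-methoxy-4-(triisopropylsilyloxy)phenyl]-2,3-dihydro-1-benzofuran-3-yl]methanol | COc1cc([C@H]2Oc3c(OC)cc(Br)cc3[C@@H]2CO)ccc1O[Si](C(C)C)(C(C)C)C(C)C | intermediate
13 | 4-hydroxybenzoic acid | OC(=O)c1ccc(O)cc1 | starting material
14 | triisopropylsilyl 4-(triisopropylsilyloxy)benzoate (not isolated) | CC(C)[Si](OC(=O)c1ccc(O[Si](C(C)C)(C(C)C)C(C)C)cc1)(C(C)C)C(C)C | intermediate
15 | 4-(triisopropylsilyloxy)benzoic acid | OC(=O)c1ccc(O[Si](C(C)C)(C(C)C)C(C)C)cc1 | intermediate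
16 | [(2S,3R)-5-bromo-7-methoxy-2-[3-methoxy-4-(triisopropylsilyloxy)phenyl]-2,3-dihydro-1-benzofuran-3-yl]methyl 4-(triisopropylsilyloxy)benzoate | COc1cc([C@H]2Oc3c(OC)cc(Br)cc3[C@@H]2COC(=O)c2ccc(O[Si](C(C)C)(C(C)C)C(C)C)cc2)ccc1O[Si](C(C)C)(C(C)C)C(C)C | intermediate
17 | prop-2-yn-1-ol | C#CCO | starting material
18 | [(2S,3R)-5-(3-hydroxyprop-1-yn-1-yl)-7-methoxy-2-[3-methoxy-4-(triisopropylsilyloxy)phenyl]-2,3-dihydro-1-benzofuran-3-yl]methyl 4-(triisopropylsilyloxy)benzoate | COc1cc([C@H]2Oc3c(OC)cc(C#CCO)cc3[C@@H]2COC(=O)c2ccc(O[Si](C(C)C)(C(C)C)C(C)C)cc2)ccc1O[Si](C(C)C)(C(C)C)C(C)C | intermediate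
19 | [(2S,3R)-5-[(1Z)-3-hydroxyprop-1-en-1-yl]-7-methoxy-2-[3-methoxy-4-(triisopropylsilyloxy)phenyl]-2,3-dihydro-1-benzofuran-3-yl]methyl 4-(triisopropylsilyloxy)benzoate | COc1cc([C@H]2Oc3c(OC)cc(/C=C\CO)cc3[C@@H]2COC(=O)c2ccc(O[Si](C(C)C)(C(C)C)C(C)C)cc2)ccc1O[Si](C(C)C)(C(C)C)C(C)C | intermediate
20 | [(2S,3R)-7-methoxy-2-[3-methoxy-4-(triisopropylsilyloxy)phenyl]-5-[(1Z)-3-oxoprop-1-en-1-yl]-2,3-dihydro-1-benzofuran-3-yl]methyl 4-(triisopropylsilyloxy)benzoate | COc1cc([C@H]2Oc3c(OC)cc(/C=C\C=O)cc3[C@@H]2COC(=O)c2ccc(O[Si](C(C)C)(C(C)C)C(C)C)cc2)ccc1O[Si](C(C)C)(C(C)C)C(C)C | intermediate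
21 | [(2S,3R)-2-(4-hydroxy-3-methoxyphenyl)-7-methoxy-5-[(1Z)-3-oxoprop-1-en-1-yl]-2,3-dihydro-1-benzofuran-3-yl]methyl 4-hydroxybenzoate | COc1cc([C@H]2Oc3c(OC)cc(/C=C\C=O)cc3[C@@H]2COC(=O)c2ccc(O)cc2)ccc1O | target

## Step count and risks

Total step count: 11. Longest linear sequence: 9 steps (5 → 6 → 9 → 11 → 12 → 16 → 18 → 19 → 20 → 21).

Steps most likely to fail:

1. Step 4 (proposed new method). Insertion of aryl–Rh into the donor-substituted, weakly aromatic C2=C3 bond may be too slow, so that protodeboronation consumes the boronic acid, or enantioface discrimination of the flat heteroarene may be poor. Fallback with known chemistry, setting out from 4 and 9 and returning at 12: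
   - Pd(II)-catalysed oxidative C2–H arylation of 4 with 9 (Pd(OAc)2, cat. Cu(OAc)2, O2, AcOH, rt) should give ethyl 5-bromo-7-methoxy-2-[3-methoxy-4-(triisopropylsilyloxy)phenyl]-1-benzofuran-3-carboxylate F1.
   - Conjugate reduction with Mg in MeOH/THF (NH4Cl, −15 → 0 °C), with transesterification and equilibration, should give racemic trans methyl 5-bromo-7-methoxy-2-[3-methoxy-4-(triisopropylsilyloxy)phenyl]-2,3-dihydro-1-benzofuran-3-carboxylate F2.
   - DIBAL-H reduction should give racemic trans [5-bromo-7-methoxy-2-[3-methoxy-4-(triisopropylsilyloxy)phenyl]-2,3-dihydro-1-benzofuran-3-yl]methanol F3, and preparative chiral SFC should deliver the (2S,3R) enantiomer 12.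

2. Step 11. The (Z)-enal may isomerize to the (E)-enal through reversible conjugate addition of fluoride, acetate or phenoxide during desilylation. Fallback, setting out from 19 and returning at 21: the silyl groups are removed first (TBAF/AcOH, THF, 0 °C) to give [(2S,3R)-2-(4-hydroxy-3-methoxyphenyl)-5-[(1Z)-3-hydroxyprop-1-en-1-yl]-7-methoxy-2,3-dihydro-1-benzofuran-3-yl]methyl 4-hydroxybenzoate F4. The allylic alcohol is then oxidized chemoselectively with activated MnO2 (CH2Cl2, rt, dark), so that the sensitive enal is formed in the last, neutral and heterogeneous operation.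

3. Step 9. Over-reduction to the saturated chain or partial Z→E isomerization on the catalyst may erode the geometry. Fallback, setting out from 16 and 17 and returning at 19, bypassing steps 8 and 9: prop-2-yn-1-ol 17 is converted by LiAlH4 hydroalumination and trapping with Bu3SnOTf into (Z)-3-(tributylstannyl)prop-2-en-1-ol F5. Stille coupling of F5 with bromide 16 (Pd2(dba)3, P(t-Bu)3, dioxane, 60 °C, fluoride-free) should transfer the alkenyl group with retention of the (Z)-geometry and give 19 directly.

Further compounds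
F1 | step 4 | ethyl 5-bromo-7-methoxy-2-[3-methoxy-4-(triisopropylsilyloxy)phenyl]-1-benzofuran-3-carboxylate | CCOC(=O)c1c(-c2ccc(O[Si](C(C)C)(C(C)C)C(C)C)c(OC)c2)oc2c(OC)cc(Br)cc12
F2 | step 4 | racemic trans methyl 5-bromo-7-methoxy-2-[3-methoxy-4-(triisopropylsilyloxy)phenyl]-2,3-dihydro-1-benzofuran-3-carboxylate (both enantiomers) | COc1cc([C@H]2Oc3c(OC)cc(Br)cc3[C@@H]2C(=O)OC)ccc1O[Si](C(C)C)(C(C)C)C(C)C.COc1cc([C@@H]2Oc3c(OC)cc(Br)cc3[C@H]2C(=O)OC)ccc1O[Si](C(C)C)(C(C)C)C(C)C
F3 | step 4 | racemic trans [5-bromo-7-methoxy-2-[3-methoxy-4-(triisopropylsilyloxy)phenyl]-2,3-dihydro-1-benzofuran-3-yl]methanol (both enantiomers) | COc1cc([C@H]2Oc3c(OC)cc(Br)cc3[C@@H]2CO)ccc1O[Si](C(C)C)(C(C)C)C(C)C.COc1cc([C@@H]2Oc3c(OC)cc(Br)cc3[C@H]2CO)ccc1O[Si](C(C)C)(C(C)C)C(C)C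
F4 | step 11 | [(2S,3R)-2-(4-hydroxy-3-methoxyphenyl)-5-[(1Z)-3-hydroxyprop-1-en-1-yl]-7-methoxy-2,3-dihydro-1-benzofuran-3-yl]methyl 4-hydroxybenzoate | COc1cc([C@H]2Oc3c(OC)cc(/C=C\CO)cc3[C@@H]2COC(=O)c2ccc(O)cc2)ccc1O
F5 | step 9 | (Z)-3-(tributylstannyl)prop-2-en-1-ol | CCCC[Sn](CCCC)(CCCC)/C=C\CO
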